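## Retrosynthetic overview
- The target comes from one neutral Pd/H2 operation on a hexabenzylated (S)-3-aroyl-1,2-diaryl-1H-indene. H2 adds anti to the C3 aryl group, which sets C1 and C2, and all six benzyl groups are cleaved in the same step.
- The aroyl-indene is disconnected at the ketone C7′–O bond. It arises by intramolecular alkyne–carbonyl metathesis of an o-alkynyl 1,2,2-triarylethanone: oxygen moves from C2 to C7′ through an oxete. This step builds the only new ring (the five-membered one) and, run as a dynamic kinetic resolution, sets C3.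
- The triarylethanone comes from Pd enolate arylation of a deoxybenzoin with a 2-bromotolane.
- Both halves come from one tolane. Hydration gives the ketone and NBS gives the bromide. The tolane itself comes from a Sonogashira coupling of two commercial benzyl ethers.

Assumption: the SMILES is read literally and decodes as (1R,2R,3R), which places the aroyl, 4-hydroxyphenyl and 3,5-dihydroxyphenyl groups all on one face of the five-membered ring (all-cis); the route is built for that isomer. Locants C1–C3, C3a and C7a are those of the target indane, and C7′ is the ketone carbon.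

## Route

Step 1
Reactants: 1 1,3-bis(benzyloxy)-5-bromobenzene; 2 1-(benzyloxy)-4-ethynylbenzene
Product: 3 1,3-bis(benzyloxy)-5-{[4-(benzyloxy)phenyl]ethynyl}benzene
Conditions: PdCl2(MeCN)2 (1 mol %), XPhos (3 mol %), Cs2CO3 (1.5 equiv), MeCN, 80 °C
Reagents that add atoms: none
Why: Copper-free Sonogashira coupling with a bulky biaryl phosphine handles the electron-rich aryl bromide, leaves the benzyl ethers untouched and creates no stereocentre.

Step 2
Reactants: 3 1,3-bis(benzyloxy)-5-{[4-(benzyloxy)phenyl]ethynyl}benzene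
Product: 4 1,5-bis(benzyloxy)-2-bromo-3-{[4-(benzyloxy)phenyl]ethynyl}benzene
Conditions: NBS (1.0 equiv), CH2Cl2, −20 °C to rt, dark
Reagents that add atoms: N-bromosuccinimide, O=C1CCC(=O)N1Br
Why: Electrophilic aromatic bromination takes the most activated and accessible carbon of the resorcinol diether ring (ortho to one OBn, para to the other, next to the slim alkyne) rather than the crowded position between the two OBn groups or the less activated mono-alkoxy ring.

Step 3
Reactants: 3 1,3-bis(benzyloxy)-5-{[4-(benzyloxy)phenyl]ethynyl}benzene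
Product: 5 1-[4-(benzyloxy)phenyl]-2-[3,5-bis(benzyloxy)phenyl]ethan-1-one
Conditions: p-TsOH·H2O (30 mol %), H2O (5 equiv), EtOH/1,4-dioxane 1:1, 90 °C
Reagents that add atoms: water, O
Why: Brønsted-acid Markovnikov alkyne hydration runs through the vinyl cation stabilised by the p-benzyloxyphenyl group, so oxygen is placed only on the carbon next to that ring.

Step 4
Reactants: 4 1,5-bis(benzyloxy)-2-bromo-3-{[4-(benzyloxy)phenyl]ethynyl}benzene; 5 1-[4-(benzyloxy)phenyl]-2-[3,5-bis(benzyloxy)phenyl]ethan-1-one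
Product: 6 (±)-1-[4-(benzyloxy)phenyl]-2-[3,5-bis(benzyloxy)phenyl]-2-(2,4-bis(benzyloxy)-6-{[4-(benzyloxy)phenyl]ethynyl}phenyl)ethan-1-one
Conditions: Pd[P(t-Bu)3]2 (4 mol %), K3PO4 (2.5 equiv), toluene, 90 °C
Reagents that add atoms: none
Why: Pd-catalysed ketone α-arylation of the acidic deoxybenzoin stops at the 1,2,2-triarylethanone because a quaternary centre cannot form, and C3 is created racemic and labile, which step 5 exploits.

Step 5
Reactants: 6 (±)-1-[4-(benzyloxy)phenyl]-2-[3,5-bis(benzyloxy)phenyl]-2-(2,4-bis(benzyloxy)-6-{[4-(benzyloxy)phenyl]ethynyl}phenyl)ethan-1-one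
Product: 9 {(1S)-5,7-bis(benzyloxy)-2-[4-(benzyloxy)phenyl]-1-[3,5-bis(benzyloxy)phenyl]-1H-inden-3-yl}[4-(benzyloxy)phenyl]methanone, via achiral triaryl enol 7 (not isolated), via indeno-fused 2H-oxete 8 (not isolated)
Conditions: IDPi acid (BINOL-derived N-triflyl imidodiphosphorimidate, wide-pocket 3,3′-aryl groups, 5 mol %; the enantiomer that delivers 9, fixed in a first screen), 4 Å MS, toluene, 0 °C to rt
Reagents that add atoms: none
Why: Proposed new method: a catalytic enantioselective alkyne–carbonyl metathesis run as a dynamic kinetic resolution. The strong chiral acid activates the aryl ketone, and the alkyne, polarised by its p-benzyloxyphenyl group, attacks C2 with its inner carbon C1 (5-exo-dig). The vinyl-cation character developing at C7′ is quenched by the carbonyl oxygen, so the new C7′–O bond closes oxete 8. Its 4π ring opening hands the oxygen to C7′ and leaves the C1=C2 bond of the indene. The same acid racemises 6 through enol 7 (doubly benzylic α-H). The confined chiral anion, ion-paired with the cationic transition state, lets only (R)-6 cyclise, with its C3 aryl turned away from the catalyst wall, and this fixes C3. Product 9 keeps its configuration because its protonated form is a stabilised hydroxyallyl cation that loses the γ-H much more slowly than 6 enolises. Closest known reaction types: racemic Lewis- or Brønsted-acid-catalysed intramolecular alkyne–carbonyl metathesis to 2-acylcycloalkenes, chiral-acid Nazarov cyclisation, and chiral-acid enol catalysis of α-branched ketones.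

Step 6
Reactants: 9 {(1S)-5,7-bis(benzyloxy)-2-[4-(benzyloxy)phenyl]-1-[3,5-bis(benzyloxy)phenyl]-1H-inden-3-yl}[4-(benzyloxy)phenyl]methanone
Product: 10 [(1R,2R,3R)-3-(3,5-dihydroxyphenyl)-4,6-dihydroxy-2-(4-hydroxyphenyl)-2,3-dihydro-1H-inden-1-yl](4-hydroxyphenyl)methanone
Conditions: H2 (10 bar), 10 % Pd/C, EtOAc/EtOH 1:1, rt; filtration, no acid or base in work-up
Reagents that add atoms: none
Why: In this heterogeneous syn-hydrogenation with hydrogenolysis the indene binds Pd on the face opposite the C3 aryl, so both new hydrogens enter cis to H-3 and push the aroyl and 4-hydroxyphenyl groups onto the face of the C3 aryl (all-cis, 1R,2R), while the six benzyl ethers fall under neutral conditions that do not enolise the contra-thermodynamic C1 centre.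

## Compound list
1 | 1,3-bis(benzyloxy)-5-bromobenzene | Brc1cc(OCc2ccccc2)cc(OCc2ccccc2)c1 | starting material
2 | 1-(benzyloxy)-4-ethynylbenzene | C#Cc1ccc(OCc2ccccc2)cc1 | starting material
3 | 1,3-bis(benzyloxy)-5-{[4-(benzyloxy)phenyl]ethynyl}benzene | C(#Cc1ccc(OCc2ccccc2)cc1)c1cc(OCc2ccccc2)cc(OCc2ccccc2)c1 | intermediate
4 | 1,5-bis(benzyloxy)-2-bromo-3-{[4-(benzyloxy)phenyl]ethynyl}benzene | Brc1c(OCc2ccccc2)cc(OCc2ccccc2)cc1C#Cc1ccc(OCc2ccccc2)cc1 | intermediate
5 | 1-[4-(benzyloxy)phenyl]-2-[3,5-bis(benzyloxy)phenyl]ethan-1-one | O=C(Cc1cc(OCc2ccccc2)cc(OCc2ccccc2)c1)c1ccc(OCc2ccccc2)cc1 | intermediate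
6 | (±)-1-[4-(benzyloxy)phenyl]-2-[3,5-bis(benzyloxy)phenyl]-2-(2,4-bis(benzyloxy)-6-{[4-(benzyloxy)phenyl]ethynyl}phenyl)ethan-1-one (racemate, no stereo label) | O=C(c1ccc(OCc2ccccc2)cc1)C(c1cc(OCc2ccccc2)cc(OCc2ccccc2)c1)c1c(OCc2ccccc2)cc(OCc2ccccc2)cc1C#Cc1ccc(OCc2ccccc2)cc1 | intermediate
7 | triaryl enol of 6, 1-[4-(benzyloxy)phenyl]-2-[3,5-bis(benzyloxy)phenyl]-2-(2,4-bis(benzyloxy)-6-{[4-(benzyloxy)phenyl]ethynyl}phenyl)ethen-1-ol (achiral, E/Z mixture, not isolated) | OC(c1ccc(OCc2ccccc2)cc1)=C(c1cc(OCc2ccccc2)cc(OCc2ccccc2)c1)c1c(OCc2ccccc2)cc(OCc2ccccc2)cc1C#Cc1ccc(OCc2ccccc2)cc1 | intermediate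
8 | indeno-fused 2H-oxete, the formal [2+2] adduct of the C2=O group across C1≡C7′: ring O–C2–C1=C7′, C2 (S) carries the 4-benzyloxyphenyl group anti to the C3 aryl, C3 (R) (not isolated) | C1(c2ccc(OCc3ccccc3)cc2)=C2c3cc(OCc4ccccc4)cc(OCc4ccccc4)c3[C@@H](c3cc(OCc4ccccc4)cc(OCc4ccccc4)c3)[C@@]2(c2ccc(OCc3ccccc3)cc2)O1 | intermediate
9 | {(1S)-5,7-bis(benzyloxy)-2-[4-(benzyloxy)phenyl]-1-[3,5-bis(benzyloxy)phenyl]-1H-inden-3-yl}[4-(benzyloxy)phenyl]methanone | O=C(c1ccc(OCc2ccccc2)cc1)C1=C(c2ccc(OCc3ccccc3)cc2)[C@H](c2cc(OCc3ccccc3)cc(OCc3ccccc3)c2)c2c(OCc3ccccc3)cc(OCc3ccccc3)cc21 | intermediate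
10 | [(1R,2R,3R)-3-(3,5-dihydroxyphenyl)-4,6-dihydroxy-2-(4-hydroxyphenyl)-2,3-dihydro-1H-inden-1-yl](4-hydroxyphenyl)methanone, all-cis | O=C(c1ccc(O)cc1)[C@H]1c2cc(O)cc(O)c2[C@@H](c2cc(O)cc(O)c2)[C@H]1c1ccc(O)cc1 | target

## Step count and weak points
Total steps: 6. Longest linear sequence: 5 (steps 1, 2, 4, 5, 6; step 3 runs in parallel on a second portion of 3).

**Step 4 (crowded enolate arylation with a di-ortho-substituted bromide).**
- Risk: slow oxidative addition or reductive elimination, and insertion of aryl-Pd into the tolane units.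
- Fallback, from 4 back to 6: the order of bond formation at C3 is reversed, so the hindered bromide meets an unhindered enolate and the hindered enolate meets an unhindered bromide.
- Bromide 4 is first coupled with commercial 1-[4-(benzyloxy)phenyl]ethan-1-one (Pd(OAc)2/XPhos, K3PO4, toluene, 100 °C). This gives 1-[4-(benzyloxy)phenyl]-2-(2,4-bis(benzyloxy)-6-{[4-(benzyloxy)phenyl]ethynyl}phenyl)ethan-1-one F1.
- F1 is then α-arylated with bromide 1, which has no ortho substituent, under the same type of catalysis to give 6.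
- Compound 5 and step 3 are then not needed, so the total stays at six steps.

**Step 5 (the proposed new step).**
- Risk: enolisation may be slower than ring closure, which leaves a plain kinetic resolution. The ee may be low with this large substrate. Competing paths are 5-endo attack of the enol carbon on the alkyne and acid-induced benzyl migration.
- Fallback with known chemistry, from 6 back to 9: 6 is cyclised by the established racemic alkyne–carbonyl metathesis (FeCl3 10 mol %, 1,2-dichloroethane, rt). This gives racemic {5,7-bis(benzyloxy)-2-[4-(benzyloxy)phenyl]-1-[3,5-bis(benzyloxy)phenyl]-1H-inden-3-yl}[4-(benzyloxy)phenyl]methanone F2.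
- F2 is separated on a preparative polysaccharide chiral phase (SFC) into 9 and the enantiomer {(1R)-5,7-bis(benzyloxy)-2-[4-(benzyloxy)phenyl]-1-[3,5-bis(benzyloxy)phenyl]-1H-inden-3-yl}[4-(benzyloxy)phenyl]methanone F3.
- F3 is returned to F2 with catalytic DBU in toluene, since its H-1 is doubly benzylic and vinylogously α to the ketone, and is then recycled.

**Step 6 (tetrasubstituted enone, labile centres).**
- Risk: debenzylation may outrun C=C saturation, giving a phenolic enone that can racemise at C3. The ketone may be over-reduced. C1 may epimerise during isolation.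
- Fallback, from 9 back to 10: the two events are separated and the C=C bond is saturated first on the fully protected, non-phenolic substrate.
- A homogeneous cationic iridium catalyst is used ([Ir(cod)(PCy3)(py)]BArF, H2 50 bar, CH2Cl2, rt). It tolerates benzyl ethers and again adds H2 anti to the C3 aryl, giving [(1R,2R,3R)-4,6-bis(benzyloxy)-2-[4-(benzyloxy)phenyl]-3-[3,5-bis(benzyloxy)phenyl]-2,3-dihydro-1H-inden-1-yl][4-(benzyloxy)phenyl]methanone F4.
- F4 has no acidic indene C–H and is debenzylated under neutral conditions (Pd(OH)2/C, H2 1 bar, THF/EtOAc, rt) to 10.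

Further compounds
F1 | step 4 | 1-[4-(benzyloxy)phenyl]-2-(2,4-bis(benzyloxy)-6-{[4-(benzyloxy)phenyl]ethynyl}phenyl)ethan-1-one | O=C(Cc1c(OCc2ccccc2)cc(OCc2ccccc2)cc1C#Cc1ccc(OCc2ccccc2)cc1)c1ccc(OCc2ccccc2)cc1
F2 | step 5 | racemic {5,7-bis(benzyloxy)-2-[4-(benzyloxy)phenyl]-1-[3,5-bis(benzyloxy)phenyl]-1H-inden-3-yl}[4-(benzyloxy)phenyl]methanone | O=C(c1ccc(OCc2ccccc2)cc1)C1=C(c2ccc(OCc3ccccc3)cc2)C(c2cc(OCc3ccccc3)cc(OCc3ccccc3)c2)c2c(OCc3ccccc3)cc(OCc3ccccc3)cc21
F3 | step 5 | {(1R)-5,7-bis(benzyloxy)-2-[4-(benzyloxy)phenyl]-1-[3,5-bis(benzyloxy)phenyl]-1H-inden-3-yl}[4-(benzyloxy)phenyl]methanone | O=C(c1ccc(OCc2ccccc2)cc1)C1=C(c2ccc(OCc3ccccc3)cc2)[C@@H](c2cc(OCc3ccccc3)cc(OCc3ccccc3)c2)c2c(OCc3ccccc3)cc(OCc3ccccc3)cc21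
F4 | step 6 | [(1R,2R,3R)-4,6-bis(benzyloxy)-2-[4-(benzyloxy)phenyl]-3-[3,5-bis(benzyloxy)phenyl]-2,3-dihydro-1H-inden-1-yl][4-(benzyloxy)phenyl]methanone | O=C(c1ccc(OCc2ccccc2)cc1)[C@H]1c2cc(OCc3ccccc3)cc(OCc3ccccc3)c2[C@@H](c2cc(OCc3ccccc3)cc(OCc3ccccc3)c2)[C@H]1c1ccc(OCc2ccccc2)cc1
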